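The vessel took its starting material at a steady rate over 3.0 h, so I counted each flask's time from mid-feed and treated conversion as a first-order approach to completion.

| flask | starting material | free catalyst | remark | time |
|---|---|---|---|---|
| north-east | 13 mM (fed, over 3.0 h) | 100 µM | run made earlier |  |
| east | 10 mM (fed, over 3.0 h) | 100 µM | run made earlier |  |
| Wednesday's | 20 mM (fed, over 3.0 h) | 200 µM |  | 25 h |
| Thursday's | 20 mM (fed, over 3.0 h) | 150 µM |  | 25 h |
| Friday's | 20 mM (fed, over 3.0 h) | 100 µM |  | 25 h |
| Saturday's | 20 mM (fed, over 3.0 h) | 30 µM |  | 25 h |
| Monday's | 20 mM (fed, over 3.0 h) | 60 µM |  | 25 h |

- north-east (time / h: product / %): 2.00: 3.0; 4.00: 10.3; 6.00: 17.5; 8.00: 24.0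
- east (time / h: product / %): 1.00: 0.8; 3.00: 6.8; 6.00: 18.8; 8.00: 25.4

(scatter of a reading: 0.3 percentage points)

- a reading or a percentage of product counts all its forms, free or not
- percentages count the whole charge, also what has not yet gone in
- no earlier run changes the charge of free catalyst; that part of a forecast is a guess

- ranking by amount of product, in percent of the starting material charged, from high to low, at 25 h (Wednesday's / Thursday's / Friday's / Saturday's / Monday's)
- the amount of product, in percent of the starting material charged of the flask you put first, at 25 h
- the amount of product, in percent of the starting material charged of the flask you put last, at 25 h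

The last readings of the two runs gave these time constants, one per charge:

τ(east) = 22.2 h, τ(north-east) = 23.7 h

The constant lengthened by 1.50 h over the 3.00 mM between the two charges, and I extended that in a straight line to 20 mM:

T = 27.2 h

I called T the catalyst clock: the pseudo-first-order time constant at 100 µM of free catalyst and this charge. I assumed that a flask's time x, counted from mid-feed, scales with its catalyst, which is a guess.

The runs slowed as they went, so T held to the end bounds product from above:

Wednesday's: x = 47.0 h, product below 1 − exp(−x/T) = 82.2 %

Saturday's: x = 7.05 h, product below 22.8 %

Saturday's x lies close to the 6.50 h behind T, so I gave that flask this one line. For Wednesday's I read the lengthening as growing with product, and let the clock grow in a straight line up to the upper bound: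

T(slow) = 49.6 h, product above 61.2 %

I tightened no further.

The forecast gave Wednesday's > Thursday's > Friday's > Monday's > Saturday's, with 79 % first and 24.5 % last, and argued: “The slowing within each run points to product inhibition.” Its top lay inside my bracket of 61.2 % to 82.2 %, and its low stood higher than my line for Saturday's.

The flasks gave Wednesday's > Thursday's > Friday's > Monday's > Saturday's, with 77.0 % for Wednesday's and 22.0 % for Saturday's.

    starting material + free catalyst → catalyst intermediate (k = 10.1 M⁻¹ min⁻¹)
    catalyst intermediate → free catalyst + product (k = 0.302 min⁻¹)
    free catalyst + product ⇌ idle complex (K = 72.9 M⁻¹, k = 0.546 M⁻¹ min⁻¹)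

Wednesday's result, read back through x, gives a clock of 32.0 h, longer than T, and at 25.0 h that flask held 48.4 % of its catalyst as idle complex. I took a neighbour of Wednesday's charged with 0.080 mM of free catalyst, whose x is 18.8 h. T puts its product below 49.9 %, and Wednesday's clock puts it near 44.4 %. At 25 h the neighbour held 46.8 % of product, with 53.1 % of the starting material left.

The earlier runs and the new flask stem from a simulated flask for substances that don't exist, and the scatter is random.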